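**Assumption:** the target SMILES has no stereocentre and no stereogenic double bond, so the compound is achiral and no enantiocontrol is needed. The target is 5-O-methylxylerythrin. The route is a paper design and has not been run.

**Retrosynthetic overview**
- Target ⇐ fluoride desilylation of its phenol TBS ether; the phenol stays masked until the end.
- Lactone ring ⇐ acid-mediated closure of an arylacetic acid onto the neighbouring methoxy-bearing ring carbon of a quinone methide, with loss of methanol; the other methoxy group is kept as the 5-OMe.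
- Quinone methide ⇐ dehydration of a tertiary aldol; the key C3–C3a bond ⇐ intermolecular aldol addition of the lithium enolate of tert-butyl (4-silyloxyphenyl)acetate to a carbonyl of C2-symmetric 2,5-dimethoxy-3,6-diphenyl-1,4-benzoquinone.
- Quinone ⇐ twofold Suzuki coupling of 2,5-dibromo-3,6-dimethoxybenzoquinone (from bromanil and NaOMe) with phenylboronic acid; ester ⇐ 4-hydroxyphenylacetic acid.
- Ring order: the six-membered carbocycle is bought, the two phenyl rings are attached, and the lactone ring is formed last.

**Step 1**
Reactants: 1 bromanil (2,3,5,6-tetrabromo-1,4-benzoquinone)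
Product: 3 2,5-dibromo-3,6-dimethoxy-1,4-benzoquinone, via tribromomethoxyquinone 2 (not isolated)
Conditions: NaOMe (2.05 equiv), MeOH, 0 °C → rt
Reagents that add atoms: sodium methoxide, [Na+].[O-]C
Why: Twofold addition–elimination (vinylogous acyl substitution) on the tetrahaloquinone, in which the first methoxy group deactivates its own enone unit so that the second methoxide enters para to it and gives the 2,5-pattern.

**Step 2**
Reactants: 3 2,5-dibromo-3,6-dimethoxy-1,4-benzoquinone; 4 phenylboronic acid (2.5 equiv)
Product: 6 2,5-dimethoxy-3,6-diphenyl-1,4-benzoquinone (polyporic acid dimethyl ether), via monophenylated bromoquinone 5 (not isolated)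
Conditions: Pd(PPh3)4 (5 mol %), K3PO4 (4 equiv), 1,4-dioxane, 90 °C, argon
Reagents that add atoms: none
Why: Twofold Suzuki–Miyaura coupling, in which the C–Br bonds of the bromoquinone (vinylogous acyl bromides) add readily to zerovalent palladium and the phosphate base avoids hydrolysis of the methoxyquinone.

**Step 3**
Reactants: 7 4-hydroxyphenylacetic acid
Product: 8 tert-butyl 2-(4-hydroxyphenyl)acetate
Conditions: t-BuOC(=NH)CCl3 (2 equiv), THF/cyclohexane, rt, no Lewis acid
Reagents that add atoms: tert-butyl 2,2,2-trichloroacetimidate, CC(C)(C)OC(=N)C(Cl)(Cl)Cl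
Why: Imidate esterification, in which the carboxylic acid protonates the imidate and captures the tert-butyl cation while the much less acidic phenol does not react without a Lewis acid.

**Step 4**
Reactants: 8 tert-butyl 2-(4-hydroxyphenyl)acetate
Product: 9 tert-butyl 2-[4-(tert-butyldimethylsilyloxy)phenyl]acetate
Conditions: TBSCl (1.2 equiv), imidazole (2.5 equiv), DMF, rt
Reagents that add atoms: tert-butyldimethylsilyl chloride, CC(C)(C)[Si](C)(C)Cl
Why: Corey silylation of the phenol, which removes the acidic O–H before enolate formation and gives an ether stable to amide bases and to anhydrous acid.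

**Step 5**
Reactants: 9 tert-butyl 2-[4-(tert-butyldimethylsilyloxy)phenyl]acetate (1.2 equiv); 6 2,5-dimethoxy-3,6-diphenyl-1,4-benzoquinone
Product: 12 tert-butyl 2-[4-(tert-butyldimethylsilyloxy)phenyl]-2-(1-hydroxy-2,5-dimethoxy-4-oxo-3,6-diphenylcyclohexa-2,5-dien-1-yl)acetate (racemic diastereomer mixture), via lithium enolate 10 (not isolated), via lithium aldolate 11 (not isolated)
Conditions: LiN(SiMe3)2 (1.15 equiv), THF, −78 °C, 45 min; cannulate into 6 in THF, −78 °C, 2 h; AcOH (1.5 equiv) at −78 °C, then warm
Reagents that add atoms: none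
Why: Intermolecular aldol addition of a hard lithium ester enolate to one of the two symmetry-equivalent quinone carbonyls (1,2-addition as in Stork–Danheiser additions to vinylogous esters, with the fully substituted ring disfavouring conjugate attack), where the cold quench prevents retro-aldol and the two new stereocentres are formed without control because both become sp2 carbons in steps 6 and 7.

**Step 6**
Reactants: 12 tertiary aldol
Product: 14 tert-butyl 2-[4-(tert-butyldimethylsilyloxy)phenyl]-2-(2,5-dimethoxy-4-oxo-3,6-diphenylcyclohexa-2,5-dien-1-ylidene)acetate (E/Z mixture), via chlorosulfite 13 (not isolated)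
Conditions: SOCl2 (1.5 equiv), pyridine (6 equiv), CH2Cl2, −20 → 0 °C
Reagents that add atoms: none
Why: Dehydration through the chlorosulfite, in which the only β-hydrogen is the acidic one α to the ester and aryl group and its loss gives the conjugated push–pull quinone methide, under water-free buffered conditions that keep both enol ethers, the silyl ether and the tert-butyl ester.

**Step 7**
Reactants: 14 quinone methide tert-butyl ester
Product: 16 3-[4-(tert-butyldimethylsilyloxy)phenyl]-5-methoxy-4,7-diphenyl-1-benzofuran-2,6-dione, via free carboxylic acid 15 (not isolated)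
Conditions: TFA/CH2Cl2 (1:3), rt; concentrate; then camphorsulfonic acid (10 mol %), toluene, 80 °C, 4 Å molecular sieves
Reagents that add atoms: none
Why: TFA cleaves the tert-butyl ester by acidolysis and protonation of the quinone methide carbonyl lets the exocyclic bond rotate, so the carboxyl oxygen adds to the adjacent methoxy-bearing ring carbon and methanol is expelled (acid-catalysed addition–elimination lactonisation of a vinylogous ester, driven by removal of methanol and relief of allylic strain), while the distant methoxy group cannot be reached and is kept because no water is present.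

**Step 8**
Reactants: 16 silyl-protected lactone
Product: 17 3-(4-hydroxyphenyl)-5-methoxy-4,7-diphenyl-1-benzofuran-2,6-dione (5-O-methylxylerythrin, the target)
Conditions: HF·pyridine, THF, 0 °C → rt
Reagents that add atoms: none
Why: Fluoride-driven desilylation (strong Si–F bond) under mildly acidic conditions frees the phenol without touching the enol lactone or the vinylogous methyl ester, which would not survive hydroxide or alkoxide.

Any of 17 already formed by partial silyl loss in step 7 simply passes through step 8 unchanged.

**Compound list**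
1 | bromanil (2,3,5,6-tetrabromo-1,4-benzoquinone) | O=C1C(Br)=C(Br)C(=O)C(Br)=C1Br | starting material
2 | 2,3,5-tribromo-6-methoxy-1,4-benzoquinone | COC1=C(Br)C(=O)C(Br)=C(Br)C1=O | intermediate
3 | 2,5-dibromo-3,6-dimethoxy-1,4-benzoquinone | COC1=C(Br)C(=O)C(OC)=C(Br)C1=O | intermediate
4 | phenylboronic acid | OB(O)c1ccccc1 | starting material
5 | 2-bromo-3,6-dimethoxy-5-phenyl-1,4-benzoquinone | COC1=C(Br)C(=O)C(OC)=C(c2ccccc2)C1=O | intermediate
6 | 2,5-dimethoxy-3,6-diphenyl-1,4-benzoquinone | COC1=C(c2ccccc2)C(=O)C(OC)=C(c2ccccc2)C1=O | intermediate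
7 | 4-hydroxyphenylacetic acid | OC(=O)Cc1ccc(O)cc1 | starting material
8 | tert-butyl 2-(4-hydroxyphenyl)acetate | CC(C)(C)OC(=O)Cc1ccc(O)cc1 | intermediate
9 | tert-butyl 2-[4-(tert-butyldimethylsilyloxy)phenyl]acetate | CC(C)(C)OC(=O)Cc1ccc(O[Si](C)(C)C(C)(C)C)cc1 | intermediate
10 | lithium enolate of 9 | [Li+].[O-]C(OC(C)(C)C)=Cc1ccc(O[Si](C)(C)C(C)(C)C)cc1 | intermediate
11 | lithium aldolate (lithium alkoxide of 12), racemic diastereomer mixture | [Li+].[O-]C1(C(C(=O)OC(C)(C)C)c2ccc(O[Si](C)(C)C(C)(C)C)cc2)C(OC)=C(c2ccccc2)C(=O)C(OC)=C1c1ccccc1 | intermediate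
12 | tert-butyl 2-[4-(tert-butyldimethylsilyloxy)phenyl]-2-(1-hydroxy-2,5-dimethoxy-4-oxo-3,6-diphenylcyclohexa-2,5-dien-1-yl)acetate, racemic diastereomer mixture | OC1(C(C(=O)OC(C)(C)C)c2ccc(O[Si](C)(C)C(C)(C)C)cc2)C(OC)=C(c2ccccc2)C(=O)C(OC)=C1c1ccccc1 | intermediate
13 | chlorosulfite of 12, stereoisomer mixture | O=S(Cl)OC1(C(C(=O)OC(C)(C)C)c2ccc(O[Si](C)(C)C(C)(C)C)cc2)C(OC)=C(c2ccccc2)C(=O)C(OC)=C1c1ccccc1 | intermediate
14 | tert-butyl 2-[4-(tert-butyldimethylsilyloxy)phenyl]-2-(2,5-dimethoxy-4-oxo-3,6-diphenylcyclohexa-2,5-dien-1-ylidene)acetate, E/Z mixture | CC(C)(C)OC(=O)C(c1ccc(O[Si](C)(C)C(C)(C)C)cc1)=C1C(OC)=C(c2ccccc2)C(=O)C(OC)=C1c1ccccc1 | intermediate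
15 | 2-[4-(tert-butyldimethylsilyloxy)phenyl]-2-(2,5-dimethoxy-4-oxo-3,6-diphenylcyclohexa-2,5-dien-1-ylidene)acetic acid, E/Z mixture | OC(=O)C(c1ccc(O[Si](C)(C)C(C)(C)C)cc1)=C1C(OC)=C(c2ccccc2)C(=O)C(OC)=C1c1ccccc1 | intermediate
16 | 3-[4-(tert-butyldimethylsilyloxy)phenyl]-5-methoxy-4,7-diphenyl-1-benzofuran-2,6-dione | COC1=C(c2ccccc2)C2=C(c3ccc(O[Si](C)(C)C(C)(C)C)cc3)C(=O)OC2=C(c2ccccc2)C1=O | intermediate
17 | 3-(4-hydroxyphenyl)-5-methoxy-4,7-diphenyl-1-benzofuran-2,6-dione | COC1=C(c2ccccc2)C2=C(c3ccc(O)cc3)C(=O)OC2=C(c2ccccc2)C1=O | target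

**Step count**
Total: 8 steps. Longest linear sequence: 6 steps (1 → 3 → 6 → 12 → 14 → 16 → 17, or equally 7 → 8 → 9 → 12 → 14 → 16 → 17).

**Three steps most likely to fail**

Step 5 (aldol addition). The risks are electron transfer from the enolate to the quinone, addition–elimination at a methoxy-bearing carbon instead of 1,2-addition, and retro-aldol of the hindered aldolate. The fallback sets out from 9 and comes back at 12. Compound 9 is deprotonated with LiN(SiMe3)2 at −78 °C and the enolate is quenched with N-bromosuccinimide to give tert-butyl 2-bromo-2-[4-(tert-butyldimethylsilyloxy)phenyl]acetate F1. Activated zinc in THF inserts into the C–Br bond to give the Reformatsky reagent, the bromozinc enolate F2, which is decanted from excess zinc so that the metal cannot reduce the quinone. F2 is added to 6 at 0 °C; the far less basic and less reducing zinc enolate adds to the carbonyl to give the bromozinc aldolate F3, which holds the adduct more firmly against retro-aldol and yields 12 on NH4Cl work-up.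

Step 6 (dehydration). The risks are retro-aldol, chloride capture of the allylic cation, and strain in the open, fully substituted quinone methide. The fallback sets out from 12 and comes back at 16 by reversing the order of events. Compound 12 is treated with TFA in CH2Cl2, which cleaves the tert-butyl ester and closes the carboxyl group onto the neighbouring methoxy-bearing carbon with loss of methanol while the tertiary alcohol is still in place. This gives 3a-hydroxy-5-methoxy-4,7-diphenyl-3-[4-(tert-butyldimethylsilyloxy)phenyl]-3,3a-dihydro-1-benzofuran-2,6-dione F4. In F4 the C3 hydrogen is α to a lactone carbonyl and the hydroxyl sits on a doubly allylic carbon, so warming with catalytic camphorsulfonic acid in toluene over molecular sieves removes water and gives the planar dione 16.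

Step 7 (lactonisation with loss of only the proximal methyl). The risks are incomplete closure, methanol returning to open the enol lactone, and partial loss of the second methoxy group. The fallback sets out from 14 and comes back at 17, and no longer depends on which methoxy group survives. Compound 14 is heated in TFA/water (9:1, 70 °C), which removes the tert-butyl ester, the silyl ether and both enol-ether methyl groups and closes the lactone to xylerythrin, 5-hydroxy-3-(4-hydroxyphenyl)-4,7-diphenyl-1-benzofuran-2,6-dione F5. Only the strongly acidic vinylogous-acid 5-OH of F5 is then methylated (MeI, 1.1 equiv, KHCO3, DMF, rt), since bicarbonate does not deprotonate the phenol; this gives 17 directly.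

**Further compounds**
F1 | step 5 | tert-butyl 2-bromo-2-[4-(tert-butyldimethylsilyloxy)phenyl]acetate | CC(C)(C)OC(=O)C(Br)c1ccc(O[Si](C)(C)C(C)(C)C)cc1
F2 | step 5 | bromozinc enolate (Reformatsky reagent) of F1 | CC(C)(C)OC(=O)C([Zn]Br)c1ccc(O[Si](C)(C)C(C)(C)C)cc1
F3 | step 5 | bromozinc aldolate (bromozinc alkoxide of 12) | Br[Zn]OC1(C(C(=O)OC(C)(C)C)c2ccc(O[Si](C)(C)C(C)(C)C)cc2)C(OC)=C(c2ccccc2)C(=O)C(OC)=C1c1ccccc1
F4 | step 6 | 3a-hydroxy-5-methoxy-4,7-diphenyl-3-[4-(tert-butyldimethylsilyloxy)phenyl]-3,3a-dihydro-1-benzofuran-2,6-dione, racemic diastereomer mixture | COC1=C(c2ccccc2)C2(O)C(c3ccc(O[Si](C)(C)C(C)(C)C)cc3)C(=O)OC2=C(c2ccccc2)C1=O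
F5 | step 7 | xylerythrin, 5-hydroxy-3-(4-hydroxyphenyl)-4,7-diphenyl-1-benzofuran-2,6-dione | OC1=C(c2ccccc2)C2=C(c3ccc(O)cc3)C(=O)OC2=C(c2ccccc2)C1=O
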